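**Retrosynthetic overview**
- The erythro (7S,8R) aryl-glycerol ether is disconnected at C7–C8: a Mg-catalysed Evans anti-aldol of an aryloxyacetyl oxazolidinone with vanillin acetate, followed by one global reduction/unmasking.
- The C8–O aryl ether is made earlier as a plain O-alkylation of the syringyl phenol with a chloroacetyl oxazolidinone, before C8 is stereogenic.
- Key step: the (2R,3R)-dihydrobenzofuran ester comes from enantioselective hydrogenation of a flat, achiral 2-aryl-benzofuran-3-carboxylate (sets C2), then epimerisation of C3 to trans.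
- The benzofuran comes from Pd carbonylative annulation of an o-alkynylphenol, itself from Sonogashira coupling of 5-iodovanillin acetal with 4-ethynyl-2,6-dimethoxyphenol (from syringaldehyde).
- Ring order: only the furan ring is built (step 4, aromatic) and then dearomatised (step 5); the three benzene rings come from vanillin/syringaldehyde feedstocks.

Assumption: 1, 3, 8, 10 and the named reagents are purchased; the ligand hand in step 5 is the one that gives 2R and must be confirmed on the first run.

**Step 1**
Reactants: 1, 5-iodovanillin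
Product: 2, 4-(1,3-dioxolan-2-yl)-2-iodo-6-methoxyphenol
Conditions: ethylene glycol (5 equiv), p-TsOH (3 mol%), toluene, Dean–Stark reflux; Et3N quench
Reagents that add atoms: ethylene glycol, OCCO
Why: Acid-catalysed acetalisation masks the aldehyde (it would compete as electrophile in step 7 and be reduced in step 8) and lowers the phenol acidity so the alkynylphenol of step 3 does not cyclise prematurely.

**Step 2**
Reactants: 3, syringaldehyde
Product: 4, 4-ethynyl-2,6-dimethoxyphenol
Conditions: Bestmann–Ohira reagent (1.8 equiv), K2CO3 (3 equiv), MeOH, rt, 36 h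
Reagents that add atoms: dimethyl (1-diazo-2-oxopropyl)phosphonate, CC(=O)C(=[N+]=[N-])P(=O)(OC)OC
Why: Seyferth–Gilbert homologation (Ohira–Bestmann variant) converts ArCHO to ArC≡CH and tolerates the free phenol with excess base and reagent.

**Step 3**
Reactants: 2, iodophenol acetal; 4, aryl alkyne
Product: 5, 4-{[5-(1,3-dioxolan-2-yl)-2-hydroxy-3-methoxyphenyl]ethynyl}-2,6-dimethoxyphenol
Conditions: PdCl2(PPh3)2 (3 mol%), CuI (2 mol%), Et3N/THF, degassed, rt
Reagents that add atoms: none
Why: Sonogashira coupling at room temperature gives the o-alkynylphenol; the basic, mild conditions keep the acetal and avoid 5-endo cyclisation to the 3-unsubstituted benzofuran.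

**Step 4**
Reactants: 5, o-alkynylphenol
Product: 6, methyl 5-(1,3-dioxolan-2-yl)-2-(4-hydroxy-3,5-dimethoxyphenyl)-7-methoxy-1-benzofuran-3-carboxylate
Conditions: PdI2 (5 mol%), thiourea (5 mol%), CBr4 (5 equiv), Cs2CO3 (4 equiv), CO (1 atm), MeOH, 40 °C
Reagents that add atoms: carbon monoxide, [C-]#[O+]; methanol, CO
Why: Pd(II) oxypalladation, CO insertion and methanolysis (carbonylative annulation of o-hydroxyarylacetylenes, CBr4 as reoxidant) close the furan ring and install the C3 ester carbon in one operation.

**Step 5 (key step)**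
Reactants: 6, benzofuran ester
Product: 7, methyl (2R,3R)-5-(1,3-dioxolan-2-yl)-2-(4-hydroxy-3,5-dimethoxyphenyl)-7-methoxy-2,3-dihydro-1-benzofuran-3-carboxylate (trans)
Conditions: [Ru(cod)(2-methylallyl)2] (5 mol%), SINpEt·HBF4 (10 mol%, the enantiomer that furnishes (2R,3R)-7), KOtBu (preformed catalyst), H2 (80 bar), toluene, 40 °C; then NaOMe (1.5 equiv), MeOH, 0 °C to rt, NH4Cl quench
Reagents that add atoms: none (H2 only)
Why: Proposed new method: enantioselective dearomative hydrogenation of a 2,3-disubstituted benzofuran-3-carboxylate, reasoned from the low resonance energy of the furan ring and the push–pull β-aryloxycinnamate character of C2=C3 (already reduced by Mg/MeOH in racemic work); the closest known reaction is Ru–bis(NHC) asymmetric hydrogenation of 2-aryl- and 2-alkylbenzofurans, where face-selective syn H2 delivery sets C2 (here 2R, giving cis-2R,3S), and NaOMe then epimerises only C3 through the ester enolate to the thermodynamic trans-(2R,3R) isomer.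

**Step 6**
Reactants: 7, phenolic dihydrobenzofuran; 8, (R)-4-benzyl-3-(chloroacetyl)oxazolidin-2-one
Product: 9, (R)-4-benzyl-3-({4-[(2R,3R)-5-(1,3-dioxolan-2-yl)-7-methoxy-3-(methoxycarbonyl)-2,3-dihydro-1-benzofuran-2-yl]-2,6-dimethoxyphenoxy}acetyl)oxazolidin-2-one
Conditions: K2CO3 (2 equiv), NaI (0.2 equiv), acetone, 45 °C
Reagents that add atoms: none
Why: Finkelstein-assisted Williamson etherification (SN2 of the hindered phenoxide on the α-halo imide); K2CO3 is too weak to epimerise C3 or cleave the imide, so existing stereocentres are untouched.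

**Step 7**
Reactants: 9, aryloxyacetyl imide; 10, vanillin acetate
Product: 11, TMS-protected anti-aldol adduct, (R)-4-benzyl-3-[(2S,3S)-3-(4-acetoxy-3-methoxyphenyl)-2-(aryloxy)-3-(trimethylsilyloxy)propanoyl]oxazolidin-2-one (aryl = the dihydrobenzofuranyl-2,6-dimethoxyphenyl unit of 9)
Conditions: MgCl2 (0.2 equiv), Et3N (2.5 equiv), TMSCl (2 equiv), 10 (1.3 equiv), EtOAc, rt, 24–48 h; neutral work-up
Reagents that add atoms: chlorotrimethylsilane, C[Si](C)(C)Cl
Why: Evans Mg-halide-catalysed direct anti-aldol (soft enolisation, TMSCl turnover) with a non-enolisable aryl aldehyde; by analogy with propionyl imides (not demonstrated for aryloxyacetyl imides), the chelated Z-enolate of the (R)-benzyl auxiliary is attacked on the face opposite benzyl through a boat transition state, giving the anti (2S,3S) adduct, which is the erythro C7/C8 pair.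

**Step 8**
Reactants: 11, aldol adduct
Product: 12, target, (2R,3S)-2-(4-{[(1S,2R)-1,3-dihydroxy-1-(4-hydroxy-3-methoxyphenyl)propan-2-yl]oxy}-3,5-dimethoxyphenyl)-3-(hydroxymethyl)-7-methoxy-2,3-dihydro-1-benzofuran-5-carbaldehyde
Conditions: LiBH4 (8 equiv), MeOH (8 equiv), THF, 0 °C to rt; then 0.5 M aq. HCl/THF, 0 °C to rt, 30–60 min
Reagents that add atoms: water, O (aldehyde oxygen on acetal hydrolysis)
Why: Hydride reduction removes the auxiliary (giving C9 CH2OH), reduces the C3 methyl ester and cleaves the aryl acetate while the acetal survives, and dilute acid then removes TMS and the dioxolane; no stereocentre is altered, and the labels at C8 (S to R) and C3 (R to S) change only through CIP priorities.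

**Compound list**
1 | 5-iodovanillin | O=Cc1cc(I)c(O)c(OC)c1 | starting material
2 | 4-(1,3-dioxolan-2-yl)-2-iodo-6-methoxyphenol | COc1cc(C2OCCO2)cc(I)c1O | intermediate
3 | syringaldehyde | COc1cc(C=O)cc(OC)c1O | starting material
4 | 4-ethynyl-2,6-dimethoxyphenol | C#Cc1cc(OC)c(O)c(OC)c1 | intermediate
5 | 4-{[5-(1,3-dioxolan-2-yl)-2-hydroxy-3-methoxyphenyl]ethynyl}-2,6-dimethoxyphenol | COc1cc(C2OCCO2)cc(C#Cc3cc(OC)c(O)c(OC)c3)c1O | intermediate
6 | methyl 5-(1,3-dioxolan-2-yl)-2-(4-hydroxy-3,5-dimethoxyphenyl)-7-methoxybenzofuran-3-carboxylate | COC(=O)c1c(-c2cc(OC)c(O)c(OC)c2)oc2c(OC)cc(C3OCCO3)cc12 | intermediate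
7 | methyl (2R,3R)-5-(1,3-dioxolan-2-yl)-2-(4-hydroxy-3,5-dimethoxyphenyl)-7-methoxy-2,3-dihydrobenzofuran-3-carboxylate | Oc1c(OC)cc([C@@H]2Oc3c(OC)cc(C4OCCO4)cc3[C@H]2C(=O)OC)cc1OC | intermediate
8 | (R)-4-benzyl-3-(chloroacetyl)oxazolidin-2-one | O=C(CCl)N1[C@H](Cc2ccccc2)COC1=O | starting material
9 | (R)-4-benzyl-3-(aryloxyacetyl)oxazolidin-2-one bearing the (2R,3R)-dihydrobenzofuran | O=C(COc1c(OC)cc([C@@H]2Oc3c(OC)cc(C4OCCO4)cc3[C@H]2C(=O)OC)cc1OC)N1[C@H](Cc2ccccc2)COC1=O | intermediate
10 | vanillin acetate (4-formyl-2-methoxyphenyl acetate) | CC(=O)Oc1ccc(C=O)cc1OC | starting material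
11 | (2S,3S) anti-aldol adduct, TMS ether | CC(=O)Oc1ccc([C@H](O[Si](C)(C)C)[C@@H](C(=O)N2[C@H](Cc3ccccc3)COC2=O)Oc2c(OC)cc([C@@H]3Oc4c(OC)cc(C5OCCO5)cc4[C@H]3C(=O)OC)cc2OC)cc1OC | intermediate
12 | CID53356209 | COc1cc([C@H](O)[C@@H](CO)Oc2c(OC)cc([C@@H]3Oc4c(OC)cc(C=O)cc4[C@H]3CO)cc2OC)ccc1O | target

**Totals**
Total steps: 8. Longest linear sequence: 7 (steps 2 or 1, then 3 to 8).

**Three steps most likely to fail**
- **Step 5** (new asymmetric hydrogenation of a tetrasubstituted, phenol-bearing benzofuran ester; ee unproven). Fallback: abandon the benzofuran and build the (2R,3R)-dihydrobenzofuran by Rh(II)-carboxylate-catalysed enantioselective intramolecular C–H insertion of a methyl 2-diazo-2-(2-benzyloxyaryl)acetate, followed by NaOMe epimerisation.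
- **Step 7** (anti selectivity and facial sense with an α-aryloxy imide are extrapolated from propionyl imides). Fallback: Bu2BOTf/i-Pr2NEt Evans syn-aldol using the (S)-auxiliary analogue of 9 (sets C8 with known sense), then Mitsunobu inversion of the C7 alcohol (4-nitrobenzoic acid, PPh3, DIAD) before the same global LiBH4 reduction.
- **Step 6** (phenoxide may attack the imide carbonyl instead of the CH2Cl). Fallback: O-alkylate 7 with allyl bromoacetate, deallylate with Pd(PPh3)4/morpholine, and form the imide last by pivaloyl mixed-anhydride acylation of (R)-4-benzyloxazolidin-2-one.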